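(The readings come from a simulation with constants of no real substance, and the scatter is random.)

At late times both earlier runs show L going slowly over to E. I take the E gained per minute and divide it by the mean of the two L readings at the ends of that stretch, which gives a first-order constant k: between 8.00 min and 15.0 min it reads 0.0224 min⁻¹ in the red run, and over the same stretch 0.0224 min⁻¹ in the violet run, both readings with their scatter. At the red rate L loses one power of ten in 103 min. I call this the decade time T: in my reckoning L falls in a straight line on a logarithmic scale, one unit per T.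

| run | time / min | D / % | Q / % | L / % | E / % |
|---|---|---|---|---|---|
| violet | 2.50 | 27.8 | 26.6 | 44.9 | 1.5 |
| violet | 5.00 | 10.9 | 12.7 | 70.7 | 4.6 |
| violet | 8.00 | 4.4 | 6.4 | 78.6 | 10.6 |
| violet | 10.0 | 2.9 | 4.3 | 80.2 | 12.4 |
| violet | 12.0 | 1.7 | 3.2 | 78.7 | 18.2 |
| violet | 15.0 | 0.7 | 1.3 | 75.4 | 22.7 |
| red | 1.00 | 45.8 | 32.9 | 20.9 | 0.1 |
| red | 3.00 | 24.5 | 6.5 | 65.5 | 2.5 |
| red | 5.00 | 9.9 | 1.2 | 83.6 | 5.6 |
| red | 8.00 | 1.6 | 0 | 85.6 | 12.0 |
| red | 12.0 | 0 | 0 | 79.8 | 19.1 |
| red | 15.0 | 0.3 | 0.5 | 75.3 | 24.6 |

(standard deviation of a reading: 0.5 percentage points)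

the same everywhere: Q 0.020 M
- violet: Z 1.2 equiv; run made earlier
- red: Z 1.9 equiv; run made earlier
- east: Z 2.50 equiv; time 15 min
- south: Z 2.50 equiv; time 30 min

- which of these there is most of at the end, counted by the Q in it, east (L / D / E / Q)
- which of these there is most of at the end, counted by the Q in it, south (L / D / E / Q)
- amount of the one of these that there is most of at the end, in percent of the Q charged, east
- amount of the one of these that there is most of at the end, in percent of the Q charged, south



To whoever takes over the bench: the flask holds Q with 2.50 equiv of Z, so Q is the limiting reagent, and east and south are this recipe read at two times. At 15 min I expect L near 75.3 %, because the red and violet runs stand level there, at 75.3 % and 75.4 %, with 1.9 equiv and 1.2 equiv of Z. So don't add Z; watch the clock. From east to south I reckon L to drop 0.146 of a decade, to 53.8 %, still ahead of the 46.2 % I reckon for E.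

The forecast names L at east with 74.5 % and L at south with 53 %, holding “so Z has no effect on this step either”; my figures for east and south are slightly higher.

The flask gives L at 74.8 % in east and L at 53.3 % in south.

    D → L (k = 0.630 min⁻¹)
    L ⇌ E (K = 31.0, k = 0.0230 min⁻¹)
    Q + Z → D (k = 38.0 M⁻¹ min⁻¹)

In south, D has a half-life of 1.1 min by its step to L, while L has 30 min by the forward step to E. Half of the turnover of D to L up to 30.0 min is done by 1.81 min, and at that time the south flask holds L at 53.3 % and E at 46.7 %. Carried from east to south, T gives 53.4 % of L. Carried from south to the same flask read at 2.0 h, it gives 7.12 %, below the 9.05 % of L that flask holds.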